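**Plan**
- Retrosynthesis: the depside ester bond (ring A C=O to the oxygen on B-C4) is cut first. Ring B is then cut at B-C6–heptyl and at B-C1–CO2H.
- Enabling feature: on ring B the heptyl (B-C6), carboxyl (B-C1) and methoxy (B-C2) groups sit on three contiguous carbons. This is the pattern left when a carbanion and then an electrophile add across the B-C6/B-C1 triple bond of a 3-methoxybenzyne, with the B-C4 oxygen carried along as a silyl ether.
- Ring B forward: fluorophenol, TIPS ether, one-flask lithiation / LiF loss / heptyllithium addition / CO2 capture, benzyl ester, free 4-OH. Both benzene rings are purchased and no ring is built.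
- Ring A forward: methyl olivetolate, 4-O-methyl ether, 2-O-benzyl ether, free acid.
- Union and end game: anhydride-mediated esterification joins the two halves, and one hydrogenolysis removes both benzyl groups.
- Stereochemistry: there is none to set. Only regiochemistry needs control (lithiation site, sense of aryne addition, 4-OH versus 2-OH alkylation).

Key step: step 3

Remark: the target has no stereocentre, axis or other stereogenic element. It is achiral, so the call for a single enantiomer places no demand on the route.

**Step 1**
Reactants: 1 3-fluoro-5-methoxyphenol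
Product: 2 (3-fluoro-5-methoxyphenoxy)triisopropylsilane
Conditions: TIPSCl, imidazole, DMF, rt
Reagents that add atoms: triisopropylsilyl chloride, CC(C)[Si](Cl)(C(C)C)C(C)C
Why: Imidazole-promoted O-silylation of a phenol should give a bulky ether that resists alkyllithiums, directs lithiation poorly and shields both of its ortho positions.

**Step 2**
Reactants: 3 1-iodoheptane
Product: 4 heptyllithium (solution in pentane–Et2O, used as such in step 3)
Conditions: t-BuLi (2.1 equiv), pentane–Et2O (3:2), −78 °C; then rt, 1 h
Reagents that add atoms: tert-butyllithium, [Li]C(C)(C)C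
Why: Lithium–iodine exchange on a primary iodide is fast at −78 °C and is made irreversible by the second equivalent of t-BuLi, which destroys the tert-butyl iodide, while the warm-up lets ether consume the small excess of t-BuLi so that only the primary alkyllithium reaches the aryne.

**Step 3**
Reactants: 2 (3-fluoro-5-methoxyphenoxy)triisopropylsilane; 4 heptyllithium; 5 carbon dioxide
Product: 10 2-heptyl-6-methoxy-4-(triisopropylsilyloxy)benzoic acid, via fluoroaryllithium 6 (not isolated), via aryne 7 (not isolated), via heptylated aryllithium 8 (not isolated), via lithium carboxylate 9 (not isolated)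
Conditions: 4 (3 equiv), THF/Et2O/pentane, −78 °C, 1 h; warm to −10 °C; recool to −78 °C, cannulate into THF saturated with CO2 (5, excess); then 1 M HCl, 0 °C
Reagents that add atoms: carbon dioxide (5), O=C=O
Why: One equivalent of 4 acts as base in a directed ortho-metalation at the only C–H flanked by fluorine and methoxy (future B-C1), giving 6, which holds at −78 °C and sheds LiF on warming to form the 3-methoxy-5-silyloxybenzyne 7 with its triple bond between future B-C6 and B-C1. A further equivalent of 4 carbolithiates 7 at B-C6, the aryne carbon remote from the methoxy group, so that the charge in 8 develops at B-C1 beside the electron-withdrawing, lithium-coordinating oxygen, and 8 then attacks 5 to give 9 and, after acidification, 10. The closest known reaction type is the addition of alkyllithiums to alkoxybenzynes generated from fluoroanisoles and 3,5-dialkoxyfluorobenzenes, followed by carbonation to 6-alkyl-2-alkoxybenzoic acids. No ring is closed and no stereocentre is created; two skeletal bonds (B-C6–heptyl and B-C1–CO2H) are formed. Three selectivities are needed: the lithiation site is fixed by the cooperative F/OMe acidification and by the bulky, weakly coordinating OTIPS group that shields both of its neighbours; the sense of addition is fixed by the methoxy-induced polarisation and distortion of the aryne, which outweighs the remote silyloxy group; and capture of 7 by 4 in preference to the hindered aryllithiums 6 and 8 is favoured by the excess of 4 and by dilution. The C–Li bonds of 6 and 8 lie para to the silyloxy group, so O-to-C silyl migration cannot intervene, and inverse addition into excess CO2 keeps the remaining alkyllithium away from the hindered carboxylate 9.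

**Step 4**
Reactants: 10 2-heptyl-6-methoxy-4-(triisopropylsilyloxy)benzoic acid
Product: 11 benzyl 2-heptyl-6-methoxy-4-(triisopropylsilyloxy)benzoate
Conditions: BnBr, KHCO3, DMF, rt
Reagents that add atoms: benzyl bromide, BrCc1ccccc1
Why: SN2 O-alkylation of the carboxylate takes place at the benzylic carbon of the reagent, so the two ortho groups that shield the carbonyl do not matter, and hydrogencarbonate is too weak a base to disturb the aryl TIPS ether.

**Step 5**
Reactants: 11 benzyl 2-heptyl-6-methoxy-4-(triisopropylsilyloxy)benzoate
Product: 12 benzyl 2-heptyl-4-hydroxy-6-methoxybenzoate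
Conditions: TBAF, AcOH (1.1 equiv each), THF, 0 °C
Reagents that add atoms: none
Why: Fluoride-induced desilylation, driven by the strong Si–F bond, should free the 4-OH quickly, while the acetic acid buffer and the hindered benzyl ester exclude acyl transfer.

**Step 6**
Reactants: 13 methyl olivetolate (methyl 2,4-dihydroxy-6-pentylbenzoate)
Product: 14 methyl 2-hydroxy-4-methoxy-6-pentylbenzoate
Conditions: MeI (1.05 equiv), K2CO3 (1.1 equiv), acetone, reflux
Reagents that add atoms: iodomethane, CI
Why: In this Williamson etherification the 2-OH is tied up in a hydrogen bond to the ester carbonyl, so a single equivalent of methyl iodide should alkylate the free, more acidic 4-OH, as is usual for resorcylate esters.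

**Step 7**
Reactants: 14 methyl 2-hydroxy-4-methoxy-6-pentylbenzoate
Product: 15 methyl 2-(benzyloxy)-4-methoxy-6-pentylbenzoate
Conditions: BnBr (1.5 equiv), K2CO3 (2 equiv), DMF, 60 °C
Reagents that add atoms: benzyl bromide, BrCc1ccccc1
Why: Williamson benzylation of the remaining chelated phenol needs only excess reagent, a dipolar aprotic solvent and gentle heating, and no other nucleophilic site is left.

**Step 8**
Reactants: 15 methyl 2-(benzyloxy)-4-methoxy-6-pentylbenzoate
Product: 17 2-(benzyloxy)-4-methoxy-6-pentylbenzoic acid, via potassium carboxylate 16 (not isolated)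
Conditions: KOH (10 equiv), DMSO–H2O (4:1), 100 °C; then cold 1 M HCl
Reagents that add atoms: potassium hydroxide, [K+].[OH-]
Why: Saponification of a di-ortho-substituted methyl benzoate calls for poorly solvated hydroxide at elevated temperature, conditions to which the benzyl and methyl ethers are inert, and cold acidification guards the electron-rich acid against decarboxylation.

**Step 9**
Reactants: 17 2-(benzyloxy)-4-methoxy-6-pentylbenzoic acid; 12 benzyl 2-heptyl-4-hydroxy-6-methoxybenzoate
Product: 19 benzyl 4-{[2-(benzyloxy)-4-methoxy-6-pentylbenzoyl]oxy}-2-heptyl-6-methoxybenzoate, via mixed trifluoroacetic anhydride 18 (not isolated)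
Conditions: (CF3CO)2O, toluene, 0 °C to rt
Reagents that add atoms: none
Why: In this trifluoroacetic anhydride-mediated esterification, the classical depside coupling, the mixed anhydride 18 of the electron-rich acid ionises readily towards an acylium ion that is insensitive to ortho hindrance and is captured by the sterically open, only hydroxyl group of 12.

**Step 10**
Reactants: 19 benzyl 4-{[2-(benzyloxy)-4-methoxy-6-pentylbenzoyl]oxy}-2-heptyl-6-methoxybenzoate
Product: 20 2-heptyl-4-[(2-hydroxy-4-methoxy-6-pentylbenzoyl)oxy]-6-methoxybenzoic acid (target)
Conditions: H2 (1 atm), 10% Pd/C, EtOAc, rt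
Reagents that add atoms: none
Why: Catalytic hydrogenolysis cleaves the benzylic C–O bonds of the ester and the ether in one neutral operation that should leave the aryl ester link, the methyl ethers and both rings untouched.

**Compound list**
1 | 3-fluoro-5-methoxyphenol | COc1cc(O)cc(F)c1 | starting material
2 | (3-fluoro-5-methoxyphenoxy)triisopropylsilane | COc1cc(F)cc(O[Si](C(C)C)(C(C)C)C(C)C)c1 | intermediate
3 | 1-iodoheptane | CCCCCCCI | starting material
4 | heptyllithium | [Li]CCCCCCC | intermediate
5 | carbon dioxide | O=C=O | starting material
6 | [2-fluoro-6-methoxy-4-(triisopropylsilyloxy)phenyl]lithium | [Li]c1c(F)cc(O[Si](C(C)C)(C(C)C)C(C)C)cc1OC | intermediate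
7 | 3-methoxy-5-(triisopropylsilyloxy)benzyne | COC1=CC(O[Si](C(C)C)(C(C)C)C(C)C)=CC#C1 | intermediate
8 | [2-heptyl-6-methoxy-4-(triisopropylsilyloxy)phenyl]lithium | [Li]c1c(CCCCCCC)cc(O[Si](C(C)C)(C(C)C)C(C)C)cc1OC | intermediate
9 | lithium 2-heptyl-6-methoxy-4-(triisopropylsilyloxy)benzoate | [Li+].[O-]C(=O)c1c(CCCCCCC)cc(O[Si](C(C)C)(C(C)C)C(C)C)cc1OC | intermediate
10 | 2-heptyl-6-methoxy-4-(triisopropylsilyloxy)benzoic acid | CCCCCCCc1cc(O[Si](C(C)C)(C(C)C)C(C)C)cc(OC)c1C(=O)O | intermediate
11 | benzyl 2-heptyl-6-methoxy-4-(triisopropylsilyloxy)benzoate | CCCCCCCc1cc(O[Si](C(C)C)(C(C)C)C(C)C)cc(OC)c1C(=O)OCc1ccccc1 | intermediate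
12 | benzyl 2-heptyl-4-hydroxy-6-methoxybenzoate | CCCCCCCc1cc(O)cc(OC)c1C(=O)OCc1ccccc1 | intermediate
13 | methyl olivetolate (methyl 2,4-dihydroxy-6-pentylbenzoate) | CCCCCc1cc(O)cc(O)c1C(=O)OC | starting material
14 | methyl 2-hydroxy-4-methoxy-6-pentylbenzoate | CCCCCc1cc(OC)cc(O)c1C(=O)OC | intermediate
15 | methyl 2-(benzyloxy)-4-methoxy-6-pentylbenzoate | CCCCCc1cc(OC)cc(OCc2ccccc2)c1C(=O)OC | intermediate
16 | potassium 2-(benzyloxy)-4-methoxy-6-pentylbenzoate | [K+].[O-]C(=O)c1c(CCCCC)cc(OC)cc1OCc1ccccc1 | intermediate
17 | 2-(benzyloxy)-4-methoxy-6-pentylbenzoic acid | CCCCCc1cc(OC)cc(OCc2ccccc2)c1C(=O)O | intermediate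
18 | 2-(benzyloxy)-4-methoxy-6-pentylbenzoic trifluoroacetic anhydride | CCCCCc1cc(OC)cc(OCc2ccccc2)c1C(=O)OC(=O)C(F)(F)F | intermediate
19 | benzyl 4-{[2-(benzyloxy)-4-methoxy-6-pentylbenzoyl]oxy}-2-heptyl-6-methoxybenzoate | CCCCCCCc1cc(OC(=O)c2c(OCc3ccccc3)cc(OC)cc2CCCCC)cc(OC)c1C(=O)OCc1ccccc1 | intermediate
20 | 2-heptyl-4-[(2-hydroxy-4-methoxy-6-pentylbenzoyl)oxy]-6-methoxybenzoic acid | CCCCCCCc1cc(OC(=O)c2c(O)cc(OC)cc2CCCCC)cc(OC)c1C(=O)O | target

**Step count**
Total step count: 10.
Longest linear sequence: 6 steps (steps 1, 3, 4, 5, 9, 10; the branch through step 2 is equally long, and the ring A branch through steps 6, 7, 8, 9, 10 has 5).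

**Steps most likely to fail**

Step 3.
- What may go wrong: the aryne may be consumed by the aryllithiums in the flask faster than by the alkyllithium. Lithiation may leak to the position between fluorine and the silyloxy group. Residual alkyllithium may attack the fresh carboxylate.
- Where the fallback runs: it sets out from 2 and comes back at 10. It forms the same two bonds in reverse order and without an aryne.
- First stage: 2 is lithiated with n-BuLi (1.05 equiv) in THF at −78 °C to 6. This is kept cold so that no LiF is lost, and it is carboxylated at once to 2-fluoro-6-methoxy-4-(triisopropylsilyloxy)benzoic acid F1.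
- Second stage: F1 is treated with 4 (2.5 equiv, one of which is spent on the acidic proton) in THF from −78 °C to 0 °C. Fluoride should be replaced by heptyl through carboxylate-assisted nucleophilic aromatic substitution. This addition–elimination is known for unprotected 2-fluorobenzoic acids with organolithium and Grignard reagents. Acidification then gives 10.

Step 9.
- What may go wrong: acyl transfer from the di-ortho-substituted acid may be sluggish. The phenol may be trifluoroacetylated in competition, or the ortho benzyl ether may be lost under the acidic conditions.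
- Where the fallback runs: it sets out from 17 and 12 and comes back at 20. It changes the protecting-group plan, so that a smaller acid is coupled under neutral conditions.
- First stage: 17 is hydrogenolysed (H2, Pd/C, EtOAc) to 2-hydroxy-4-methoxy-6-pentylbenzoic acid F2.
- Second stage: the chelated ortho hydroxyl of F2 needs no protection, so it is condensed with 12 by DCC in toluene (carbodiimide depside coupling). This gives benzyl 2-heptyl-4-[(2-hydroxy-4-methoxy-6-pentylbenzoyl)oxy]-6-methoxybenzoate F3.
- Third stage: hydrogenolysis of the single benzyl ester of F3 gives 20.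

Step 8.
- What may go wrong: hydrolysis may stall because the ester carbonyl is shielded on both sides. The electron-rich acid may decarboxylate during long heating or on acidification.
- Where the fallback runs: it sets out from 15 and comes back at 17 by a redox detour that avoids hot base.
- First stage: LiAlH4 in THF reduces 15 to [2-(benzyloxy)-4-methoxy-6-pentylphenyl]methanol F4.
- Second stage: MnO2 in CH2Cl2 oxidises F4 to 2-(benzyloxy)-4-methoxy-6-pentylbenzaldehyde F5.
- Third stage: a Pinnick oxidation (NaClO2, NaH2PO4, 2-methyl-2-butene, t-BuOH–H2O, rt) converts F5 into 17.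

**Further compounds**
F1 | step 3 | 2-fluoro-6-methoxy-4-(triisopropylsilyloxy)benzoic acid | COc1cc(O[Si](C(C)C)(C(C)C)C(C)C)cc(F)c1C(=O)O
F2 | step 9 | 2-hydroxy-4-methoxy-6-pentylbenzoic acid | CCCCCc1cc(OC)cc(O)c1C(=O)O
F3 | step 9 | benzyl 2-heptyl-4-[(2-hydroxy-4-methoxy-6-pentylbenzoyl)oxy]-6-methoxybenzoate | CCCCCCCc1cc(OC(=O)c2c(O)cc(OC)cc2CCCCC)cc(OC)c1C(=O)OCc1ccccc1
F4 | step 8 | [2-(benzyloxy)-4-methoxy-6-pentylphenyl]methanol | CCCCCc1cc(OC)cc(OCc2ccccc2)c1CO
F5 | step 8 | 2-(benzyloxy)-4-methoxy-6-pentylbenzaldehyde | CCCCCc1cc(OC)cc(OCc2ccccc2)c1C=O
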